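Ring B is disconnected at C1–C2. Quaternary, methyl-bearing C1 neighbours oxygenated C10 in ring A and is tied to carbinol C4 only by the bare C2–C3 bridge. C10 is therefore treated as a ketone enol derivative and C2–C3 as an ethynyl group on C4. A cationic gold catalyst lets C1 of a silyl dienol ether add to the alkyne terminus. In one operation this closes ring B, creates quaternary C1 cis to C5–H and restores the C8–C10 enone. The precursor is a ring A cycloheptadiene bearing the C4–C6 stereotriad, built by Evans aldol, ring-closing metathesis and chelate-controlled ethynylation.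

Key step: step 12

Numbering:
- C1 = ring-fusion carbon with the methyl group.
- C2 and C3 = the two CH2 groups of ring B.
- C4 = isopropyl carbinol.
- C5 = ring-fusion CH.
- C6 = carbon with the 4-hydroxybenzoate.
- C7 = CH2.
- C8 = methyl-bearing alkene carbon.
- C9 = alkene CH.
- C10 = carbon with the isovalerate.
- Ring A = C1, C5–C10 (seven-membered); ring B = C1–C5 (five-membered).

Reading of the target: (1R,4S,5S,6R,10S). C1–CH3, C5–H and C4–OH lie on one face (α). C6–O, C10–O and the isopropyl group lie on the other (β). The bicycle is therefore cis-fused.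

Remark on the chemistry: C1 is carried as a mixture of epimers from the conjugate allylation until it becomes sp2 in step 11. The SMILES of these compounds leave C1 undefined.

Step 1
Reactants: 1 (4S)-4-benzyl-1,3-oxazolidin-2-one; 2 crotonic anhydride
Product: 3 (4S)-4-benzyl-3-[(E)-but-2-enoyl]-1,3-oxazolidin-2-one
Conditions: LiCl, Et3N, THF, −20 °C to rt
Reagents that add atoms: none
Why: Lithium chloride/amine-promoted N-acylation of an oxazolidinone by an anhydride is a mild standard imide synthesis that leaves the auxiliary stereocentre and the E-alkene untouched.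

Step 2
Reactants: 3 N-crotonyl imide; 4 allyltrimethylsilane
Product: 5 (4S)-4-benzyl-3-(3-methylhex-5-enoyl)-1,3-oxazolidin-2-one (both C1 epimers)
Conditions: TiCl4, CH2Cl2, −78 to −20 °C; aq NH4Cl
Reagents that add atoms: none
Why: Hosomi–Sakurai conjugate allylation, in which TiCl4 chelates both imide carbonyls and activates the enoyl unit for 1,4-attack of the allylsilane, and the new C1 centre needs no control because it is flattened in step 11.

Step 3
Reactants: 6 3-methylbut-3-en-1-ol
Product: 7 3-methylbut-3-enal
Conditions: Dess–Martin periodinane, CH2Cl2, 0 °C to rt; cold aq NaHCO3/Na2S2O3 wash; used at once as dried CH2Cl2 solution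
Reagents that add atoms: none
Why: Dess–Martin oxidation runs under near-neutral conditions, which should keep the β,γ-unsaturated aldehyde from slipping into conjugation.

Step 4
Reactants: 5 N-(3-methylhex-5-enoyl) imide; 7 3-methylbut-3-enal
Product: 10 (4S)-4-benzyl-3-[(2S,3R)-3-hydroxy-5-methyl-2-(pent-4-en-2-yl)hex-5-enoyl]-1,3-oxazolidin-2-one (5S,6R), via Z-boron enolate 8 (not isolated), via boron aldolate 9 (not isolated)
Conditions: Bu2BOTf, Et3N, CH2Cl2, 0 °C; 7, −78 to 0 °C; pH 7 buffer, MeOH, 30% H2O2, 0 °C
Reagents that add atoms: dibutylboron triflate, CCCCB(CCCC)OS(=O)(=O)C(F)(F)F (boron and butyl groups stay only in 8 and 9)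
Why: Evans syn aldol, in which the Z-boron enolate reacts through a chair Zimmerman–Traxler transition state on the face away from the benzyl group of the (S)-auxiliary, setting 5S and 6R (syn) for both C1 epimers.

Step 5
Reactants: 10 aldol adduct
Product: 11 (4S)-4-benzyl-3-{[(1S,2R)-2-hydroxy-4,7-dimethylcyclohept-4-en-1-yl]carbonyl}-1,3-oxazolidin-2-one (ring A closed; 5S,6R)
Conditions: second-generation Grubbs catalyst RuCl2(=CHPh)(PCy3)(H2IMes) (5 mol%), CH2Cl2 (0.005 M), reflux
Reagents that add atoms: none
Why: Ring-closing metathesis of the monosubstituted and the 1,1-disubstituted terminal alkene closes ring A as the trisubstituted cycloheptene with loss of ethene, and it is run before the alkyne is present (no enyne metathesis) and before the acyl substitutions so that C5 is tied back and less hindered.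

Step 6
Reactants: 11 cycloheptene imide
Product: 12 (1S,2R)-2-hydroxy-N-methoxy-N,4,7-trimethylcyclohept-4-ene-1-carboxamide
Conditions: MeONHMe·HCl, AlMe3, THF, −20 °C to rt; aq potassium sodium tartrate
Reagents that add atoms: N,O-dimethylhydroxylamine hydrochloride, CNOC.Cl
Why: Aluminium amide transamination (Weinreb amide synthesis), in which the cis C6 hydroxyl binds aluminium and steers the nucleophile to the exocyclic carbonyl, so the auxiliary leaves intact and C5 is not epimerised.

Step 7
Reactants: 12 Weinreb amide; 13 isopropylmagnesium chloride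
Product: 14 1-[(1S,2R)-2-hydroxy-4,7-dimethylcyclohept-4-en-1-yl]-2-methylpropan-1-one (C4 ketone; 5S,6R)
Conditions: 13 (4 equiv), THF, 0 °C to rt; aq NH4Cl
Reagents that add atoms: none
Why: Weinreb ketone synthesis, in which the Grignard reagent first deprotonates the hydroxyl, then adds once to the N-methoxy-N-methyl amide, and the base-sensitive β-hydroxy ketone is released only on quenching.

Step 8
Reactants: 14 β-hydroxy isopropyl ketone; 15 ethynylmagnesium bromide
Product: 17 (3S)-3-[(1S,2R)-2-hydroxy-4,7-dimethylcyclohept-4-en-1-yl]-4-methylpent-1-yn-3-ol (4S,5S,6R), via magnesium alkoxide chelate 16 (not isolated)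
Conditions: 15 (5 equiv), LaCl3·2LiCl (1 equiv), THF, −78 to −10 °C; aq NH4Cl
Reagents that add atoms: none
Why: Cram-chelate addition, in which the first equivalent of 15 turns the C6 hydroxyl into a magnesium alkoxide that binds the cis C4 carbonyl in a six-membered chelate cis-fused to ring A, so the small acetylide (helped by LaCl3·2LiCl against enolisation) should enter only from the carbonyl face turned away from C1 and C7, giving 4S.

Step 9
Reactants: 17 diol
Product: 18 C4,C6-bis(triethylsilyl) ether of 17 (4S,5S,6R)
Conditions: TESOTf (3 equiv), 2,6-lutidine, CH2Cl2, −78 °C to rt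
Reagents that add atoms: triethylsilyl triflate, CC[Si](CC)(CC)OS(=O)(=O)C(F)(F)F
Why: Silyl triflate/lutidine silylation is strong enough for the hindered tertiary propargylic alcohol, and separate TES groups are chosen because a cyclic 1,3-diol protecting group would have to become trans-fused to ring B with axial isopropyl and C7 groups and would work against step 12.

Step 10
Reactants: 18 bis-TES cycloheptene
Product: 19 ring A enone, (5R,6S)-3,7-dimethyl-6-[(3S)-4-methyl-3-(triethylsilyloxy)pent-1-yn-3-yl]-5-(triethylsilyloxy)cyclohept-2-en-1-one (4S,5S,6R in route numbering)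
Conditions: dirhodium tetracaprolactamate Rh2(cap)4 (1 mol%), t-BuOOH (5 equiv, decane), K2CO3 (0.5 equiv), CH2Cl2, rt
Reagents that add atoms: tert-butyl hydroperoxide, CC(C)(C)OO
Why: Dirhodium-catalysed allylic oxidation, in which the tert-butylperoxyl radical should abstract hydrogen at C10 because C7 is deactivated and shielded by the neighbouring silyloxy group, the methyl C–H bonds are stronger and the alkyne has no propargylic hydrogen, so oxygenation at the secondary allyl terminus leads to the β-methyl enone.

Step 11
Reactants: 19 ring A enone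
Product: 21 cross-conjugated TBS dienol ether (C10–OTBS, C10=C1 and C8=C9 double bonds, methyl on C1 and C8, C5 bearing the C4(OTES)(i-Pr)(C≡CH) group, C6–OTES; 4S,5S,6R), via lithium dienolate 20 (not isolated)
Conditions: LiN(SiMe3)2 (1.2 equiv), THF, −78 to −40 °C; TBSOTf (1.2 equiv), −78 °C; Et3N, pentane/aq NaHCO3
Reagents that add atoms: tert-butyldimethylsilyl triflate, CC(C)(C)[Si](C)(C)OS(=O)(=O)C(F)(F)F; lithium hexamethyldisilazide, [Li]N([Si](C)(C)C)[Si](C)(C)C (lithium stays only in 20)
Why: Kinetic α′-deprotonation of an enone by a carbonyl-bound lithium amide removes C1–H and not the γ-hydrogens at C7 or on the C8 methyl group (which amine/silyl triflate conditions would favour), hexamethyldisilazide is too weak a base to hold the alkyne as acetylide, and O-silylation fixes the C10=C1 enol ether while merging both C1 epimers.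

Step 12
Reactants: 21 TBS dienol ether with C4 ethynyl carbinol
Product: 23 cis-fused bicyclic dienone (C10 ketone, C8=C9 and C2=C3 alkenes, C4–OTES, C6–OTES; 1R,4R,5S,6R), via alkenylgold oxocarbenium ion 22 (not isolated)
Conditions: Ph3PAuNTf2 (5 mol%), i-PrOH (3 equiv), CH2Cl2, rt
Reagents that add atoms: Ph3PAuNTf2, O=S(=O)(N([Au-][P+](c1ccccc1)(c1ccccc1)c1ccccc1)S(=O)(=O)C(F)(F)F)C(F)(F)F (catalyst atoms stay only in 22)
Why: Ph3PAu+ binds the terminal alkyne, C1 of the C10=C1 silyl enol ether adds anti to gold at the alkyne terminus C2 to give 22, and 2-propanol takes over the TBS group while its proton cleaves the C3–Au bond, which returns the C8=C9–C10=O enone and the catalyst. The closest known reaction type is the gold-catalysed Conia-ene-type carbocyclisation of silyl enol ethers onto alkynes, established for cyclic enol ethers that build quaternary carbons and for enone-derived dienol ethers. Ring B closes in the five-endo-dig mode; four-exo attack at C3 is out of reach and bonding through C10 (six-endo) would leave a cation at C1 without oxygen support, so the polarity of the enol ether fixes the regiochemistry. The only new stereocentre, C1, is controlled by C5: the two-atom C4–C3 tether reaches only the enol ether face on which C4 stands, so C2 and C4 become cis, C1–CH3 ends up cis to C5–H (1R), and a trans-fused cyclopentene cannot form. Allylic strain between the C1 methyl group and the bulky C4 substituent holds the C5–C4 bond roughly perpendicular to the diene plane, which places the alkyne over C1. The step needs carbon attack to outrun loss of silyl groups and propargylic ionisation, which is secured by TES rather than a more labile silyl group on the C4 and C6 oxygens, by an acid- and silver-free catalyst and by a hindered alcohol as the only proton source.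

Step 13
Reactants: 23 bicyclic dienone
Product: 24 bicyclic enone with saturated C2–C3 (1R,4S,5S,6R)
Conditions: H2 (4 atm), RhCl(PPh3)3 (15 mol%), toluene–EtOH, rt
Reagents that add atoms: none
Why: Homogeneous hydrogenation with RhCl(PPh3)3 is governed by alkene substitution, so the cis-disubstituted C2=C3 bond should be saturated while the trisubstituted conjugated C8=C9 bond and the ketone stay, and no stereocentre is created.

Step 14
Reactants: 24 bicyclic enone
Product: 25 C10 allylic alcohol (1R,4S,5S,6R,10S)
Conditions: NaBH4, CeCl3·7H2O, MeOH, −78 to −40 °C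
Reagents that add atoms: none
Why: Luche reduction gives clean 1,2-attack, and hydride should come from the convex α face (the side of C1–CH3 and C5–H) because ring B, whose C2 stands pseudo-axial next to C10 when bulky C4 is pseudo-equatorial on ring A, and the C6 silyloxy group cover the β face, which gives the 10β (10S) alcohol.

Step 15
Reactants: 25 allylic alcohol; 26 isovaleryl chloride
Product: 27 C10 isovalerate (C4–OTES, C6–OTES)
Conditions: 26, pyridine, DMAP, CH2Cl2, 0 °C to rt
Reagents that add atoms: none
Why: DMAP-catalysed acylation with an acid chloride is reactive enough for the neopentyl-type secondary alcohol, which is the only free hydroxyl, and proceeds with retention at C10.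

Step 16
Reactants: 27 bis-TES isovalerate
Product: 28 C4,C6-diol C10-isovalerate
Conditions: HF·pyridine, pyridine, THF, 0 °C to rt
Reagents that add atoms: none
Why: Buffered fluoride cleavage of both TES ethers is mildly acidic, so neither ester migration nor ionisation of the allylic isovalerate is expected.

Step 17
Reactants: 29 4-hydroxybenzoic acid
Product: 31 4-(tert-butyldimethylsilyloxy)benzoic acid, via bis-TBS derivative 30 (not isolated)
Conditions: TBSCl (2.5 equiv), imidazole, DMF, rt; AcOH–THF–H2O, rt
Reagents that add atoms: tert-butyldimethylsilyl chloride, CC(C)(C)[Si](C)(C)Cl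
Why: Exhaustive silylation followed by selective hydrolysis works because a silyl ester is far more labile to aqueous acid than an aryl silyl ether.

Step 18
Reactants: 28 diol; 31 4-(tert-butyldimethylsilyloxy)benzoic acid
Product: 32 C6 4-(tert-butyldimethylsilyloxy)benzoate C10 isovalerate with free C4–OH
Conditions: DCC, DMAP, CH2Cl2, rt
Reagents that add atoms: none
Why: Steglich esterification acylates the secondary C6 hydroxyl only, since the tertiary C4 hydroxyl flanked by isopropyl and ring carbons is inert under these conditions, and C6 keeps its configuration.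

Step 19
Reactants: 32 silyl-protected diester
Product: 33 target, (1R,4S,5S,6R,10S)
Conditions: HF·pyridine, THF, 0 °C to rt
Reagents that add atoms: none
Why: Fluoride cleavage of the aryl silyl ether is fast and orthogonal to both esters, the tertiary alcohol and the alkene.

Compound list
1 | (4S)-4-benzyl-1,3-oxazolidin-2-one | O=C1N[C@@H](Cc2ccccc2)CO1 | starting material
2 | crotonic anhydride | C/C=C/C(=O)OC(=O)/C=C/C | starting material
3 | (4S)-4-benzyl-3-[(E)-but-2-enoyl]-1,3-oxazolidin-2-one | C/C=C/C(=O)N1C(=O)OC[C@@H]1Cc1ccccc1 | intermediate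
4 | allyltrimethylsilane | C=CC[Si](C)(C)C | starting material
5 | (4S)-4-benzyl-3-(3-methylhex-5-enoyl)-1,3-oxazolidin-2-one | C=CCC(C)CC(=O)N1C(=O)OC[C@@H]1Cc1ccccc1 | intermediate
6 | 3-methylbut-3-en-1-ol | C=C(C)CCO | starting material
7 | 3-methylbut-3-enal | C=C(C)CC=O | intermediate
8 | Z-dibutylboron enolate of 5 | CCCCB(CCCC)O/C(=C\C(C)CC=C)N1C(=O)OC[C@@H]1Cc1ccccc1 | intermediate
9 | dibutylboron aldolate | O=C([C@@H](C(C)CC=C)[C@H](OB(CCCC)CCCC)CC(C)=C)N1C(=O)OC[C@@H]1Cc1ccccc1 | intermediate
10 | syn aldol adduct (5S,6R) | O=C([C@@H](C(C)CC=C)[C@H](O)CC(C)=C)N1C(=O)OC[C@@H]1Cc1ccccc1 | intermediate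
11 | ring A cycloheptene imide (5S,6R) | CC1=CCC(C)[C@H](C(=O)N2C(=O)OC[C@@H]2Cc2ccccc2)[C@H](O)C1 | intermediate
12 | ring A Weinreb amide (5S,6R) | CC1=CCC(C)[C@H](C(=O)N(C)OC)[C@H](O)C1 | intermediate
13 | isopropylmagnesium chloride | CC(C)[Mg]Cl | starting material
14 | ring A β-hydroxy isopropyl ketone (5S,6R) | CC1=CCC(C)[C@H](C(=O)C(C)C)[C@H](O)C1 | intermediate
15 | ethynylmagnesium bromide | C#C[Mg]Br | starting material
16 | bromomagnesium alkoxide chelate of 14 | CC1=CCC(C)[C@H](C(=O)C(C)C)[C@H](O[Mg]Br)C1 | intermediate
17 | C4 ethynyl carbinol diol (4S,5S,6R) | CC1=CCC(C)[C@H]([C@@](O)(C(C)C)C#C)[C@H](O)C1 | intermediate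
18 | bis-TES ether of 17 | CC1=CCC(C)[C@H]([C@@](O[Si](CC)(CC)CC)(C(C)C)C#C)[C@H](O[Si](CC)(CC)CC)C1 | intermediate
19 | ring A enone (4S,5S,6R) | CC1=CC(=O)C(C)[C@H]([C@@](O[Si](CC)(CC)CC)(C(C)C)C#C)[C@H](O[Si](CC)(CC)CC)C1 | intermediate
20 | lithium cross-conjugated dienolate | CC1=CC(O[Li])=C(C)[C@H]([C@@](O[Si](CC)(CC)CC)(C(C)C)C#C)[C@H](O[Si](CC)(CC)CC)C1 | intermediate
21 | TBS dienol ether, key-step precursor (4S,5S,6R) | CC1=CC(O[Si](C)(C)C(C)(C)C)=C(C)[C@H]([C@@](O[Si](CC)(CC)CC)(C(C)C)C#C)[C@H](O[Si](CC)(CC)CC)C1 | intermediate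
22 | C3-alkenylgold C10-silyloxocarbenium triflimide | CC1=CC(=[O+][Si](C)(C)C(C)(C)C)[C@]2(C)C=C([Au-][P+](c3ccccc3)(c3ccccc3)c3ccccc3)[C@](O[Si](CC)(CC)CC)(C(C)C)[C@@H]2[C@H](O[Si](CC)(CC)CC)C1.O=S(=O)([N-]S(=O)(=O)C(F)(F)F)C(F)(F)F | intermediate
23 | cis-fused bicyclic dienone, key-step product (1R,4R,5S,6R) | CC1=CC(=O)[C@]2(C)C=C[C@](O[Si](CC)(CC)CC)(C(C)C)[C@@H]2[C@H](O[Si](CC)(CC)CC)C1 | intermediate
24 | bicyclic enone, C2–C3 saturated (1R,4S,5S,6R) | CC1=CC(=O)[C@]2(C)CC[C@](O[Si](CC)(CC)CC)(C(C)C)[C@@H]2[C@H](O[Si](CC)(CC)CC)C1 | intermediate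
25 | C10 allylic alcohol (1R,4S,5S,6R,10S) | CC1=C[C@H](O)[C@]2(C)CC[C@](O[Si](CC)(CC)CC)(C(C)C)[C@@H]2[C@H](O[Si](CC)(CC)CC)C1 | intermediate
26 | isovaleryl chloride | CC(C)CC(=O)Cl | starting material
27 | C10 isovalerate bis-TES ether | CC1=C[C@H](OC(=O)CC(C)C)[C@]2(C)CC[C@](O[Si](CC)(CC)CC)(C(C)C)[C@@H]2[C@H](O[Si](CC)(CC)CC)C1 | intermediate
28 | C4,C6-diol C10-isovalerate | CC1=C[C@H](OC(=O)CC(C)C)[C@]2(C)CC[C@](O)(C(C)C)[C@@H]2[C@H](O)C1 | intermediate
29 | 4-hydroxybenzoic acid | O=C(O)c1ccc(O)cc1 | starting material
30 | tert-butyldimethylsilyl 4-(tert-butyldimethylsilyloxy)benzoate | CC(C)(C)[Si](C)(C)Oc1ccc(C(=O)O[Si](C)(C)C(C)(C)C)cc1 | intermediate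
31 | 4-(tert-butyldimethylsilyloxy)benzoic acid | CC(C)(C)[Si](C)(C)Oc1ccc(C(=O)O)cc1 | intermediate
32 | C6 4-(TBSO)benzoate C10 isovalerate | CC1=C[C@H](OC(=O)CC(C)C)[C@]2(C)CC[C@](O)(C(C)C)[C@@H]2[C@H](OC(=O)c2ccc(O[Si](C)(C)C(C)(C)C)cc2)C1 | intermediate
33 | CNP0086724.3 | CC1=C[C@H](OC(=O)CC(C)C)[C@]2(C)CC[C@](O)(C(C)C)[C@@H]2[C@H](OC(=O)c2ccc(O)cc2)C1 | target

Total step count: 19. Longest linear sequence: 17 (steps 1, 2, 4–16, 18, 19).

Steps most likely to fail

1. Step 12. The silyl enol ether may be protodesilylated before the C–C bond forms. Gold may trigger ionisation or rearrangement at the propargylic C4–O bond. The crowded C4 centre may also populate rotamers that keep the alkyne away from C1. The fallback replaces π-acid activation by an enolate/alkenylpalladium coupling; it sets out from 19 and comes back at 23. The terminal alkyne of 19 is iodinated (N-iodosuccinimide, cat. AgNO3, acetone) to the iodoalkyne F1. Diimide (2-nitrobenzenesulfonyl hydrazide, Et3N) reduces it syn to the (Z)-alkenyl iodide F2 without touching the trisubstituted enone. Pd(PPh3)4 with t-BuOK in THF then joins the C1 enolate to C2 (intramolecular ketone α-alkenylation on zerovalent palladium). The same tether again allows only the cis-fused 23.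

2. Step 8. The magnesium aldolate may open by retro-aldol cleavage of C5–C6. The very hindered ketone may be enolised instead of attacked. Facial selectivity may erode if the chelate is not maintained in THF. The fallback exchanges the anionic alkoxide chelate for a neutral ether chelate, which removes the retro-aldol channel; it sets out from 14 and comes back at 17. The C6 hydroxyl is protected (4-methoxybenzyl trichloroacetimidate, cat. Sc(OTf)3, toluene, 0 °C) as the 4-methoxybenzyl ether F3. F3 is pre-complexed with MgBr2·OEt2 in CH2Cl2 at −78 °C and treated with 15, which should attack the bidentate chelate from the same open face and give the protected propargylic alcohol F4. DDQ in CH2Cl2/pH 7 buffer then releases 17.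

3. Step 10. Hydrogen abstraction at C7 or at the C8 methyl group, trapping of the allyl radical at its tertiary terminus, and over-oxidation would all lower regiocontrol. The fallback fixes the regiochemistry by polar steps; it sets out from 18 and comes back at 19. Epoxidation of C8=C9 (mCPBA, NaHCO3, CH2Cl2; the alkyne is inert) gives the epoxide F5. Sodium phenylselenide (PhSeSePh, NaBH4, EtOH) opens it at the secondary carbon C9 to the hydroxy selenide F6. H2O2 oxidation and selenoxide syn-elimination can only run towards C10 and give the tertiary allylic alcohol F7. Pyridinium chlorochromate, C5H5NH[CrO3Cl], in CH2Cl2 effects the Babler–Dauben oxidative 1,3-transposition to 19. The C8/C9 stereocentres of F5–F7 are irrelevant.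

Further compounds
F1 | step 12 | iodoalkyne of enone 19 | CC1=CC(=O)C(C)[C@H]([C@@](O[Si](CC)(CC)CC)(C(C)C)C#CI)[C@H](O[Si](CC)(CC)CC)C1
F2 | step 12 | (Z)-alkenyl iodide of enone 19 | CC1=CC(=O)C(C)[C@H]([C@@](O[Si](CC)(CC)CC)(C(C)C)/C=C\I)[C@H](O[Si](CC)(CC)CC)C1
F3 | step 8 | C6 4-methoxybenzyl ether of 14 | CC1=CCC(C)[C@H](C(=O)C(C)C)[C@H](OCc2ccc(OC)cc2)C1
F4 | step 8 | C6 4-methoxybenzyl ether of 17 | CC1=CCC(C)[C@H]([C@@](O)(C(C)C)C#C)[C@H](OCc2ccc(OC)cc2)C1
F5 | step 10 | C8,C9-epoxide of 18 | CC12OC1CC(C)[C@H]([C@@](O[Si](CC)(CC)CC)(C(C)C)C#C)[C@H](O[Si](CC)(CC)CC)C2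
F6 | step 10 | C8-hydroxy C9-phenylselenide | CC1(O)C([Se]c2ccccc2)CC(C)[C@H]([C@@](O[Si](CC)(CC)CC)(C(C)C)C#C)[C@H](O[Si](CC)(CC)CC)C1
F7 | step 10 | C8 tertiary allylic alcohol with C9=C10 alkene | CC1(O)C=CC(C)[C@H]([C@@](O[Si](CC)(CC)CC)(C(C)C)C#C)[C@H](O[Si](CC)(CC)CC)C1
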